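**Retrosynthetic overview**
- The strategy rests on the only ring, a benzene ring carrying the propenoate chain on C1, the prenyl group on C3 and the acyloxy oxygen on C4. This 1,3,4-pattern is that of a 2-prenyl-1-methoxy-3-silyloxybutadiene joined to propynal.
- Late disconnections: the aryl ester C4–O–acyl bond (phenol + (S)-3-acetoxybutanoyl chloride) and the cinnamate C=C bond (Wittig olefination of the aryl aldehyde).
- Ring formation: one [4+2] cycloaddition forms ring bonds C1–C2 and C5–C6; loss of methanol and of the silyl group then gives the para-formyl phenol with the prenyl group already in place.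
- Diene: from the (E)-β-methoxy enone, itself built by conjugate addition of a 2-methylpropenyl Grignard reagent to but-3-en-2-one with silyl trapping, orthoformate addition and loss of methanol.
- The one stereocentre comes from (S)-3-hydroxybutanoic acid and is never part of a bond-forming event.

Key step: step 6

Remark: base-mediated formylation of a methyl n-alkyl ketone is expected mainly at the methyl group, so the C3-formyl pattern is built from a regiodefined silyl enol ether made by conjugate addition; 3 is carried on as its mixture of double-bond isomers, because that geometry is lost in step 2.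

**Step 1**
Reactants: 1 but-3-en-2-one; 2 2-methylprop-1-enylmagnesium bromide
Product: 3 (Z)-6-methyl-2-(trimethylsilyloxy)hepta-2,5-diene (taken on together with any E isomer)
Conditions: CuBr·SMe2 (5 mol%), TMSCl, HMPA, THF, –78 °C; then Et3N, pentane, cold aq. NaHCO3
Reagents that add atoms: chlorotrimethylsilane, C[Si](C)(C)Cl
Why: Copper-catalysed, chlorosilane-accelerated conjugate addition of the alkenyl Grignard reagent puts the 2-methylpropenyl group on the terminal carbon of the enone and traps the enolate on oxygen, so the enol double bond is fixed regiospecifically between C2 and C3 of the heptenone chain.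

**Step 2**
Reactants: 3 (Z)-6-methyl-2-(trimethylsilyloxy)hepta-2,5-diene
Product: 4 3-(dimethoxymethyl)-6-methylhept-5-en-2-one (racemic)
Conditions: HC(OMe)3, TMSOTf (10 mol%), CH2Cl2, –78 °C; then Et3N, aq. NaHCO3
Reagents that add atoms: trimethyl orthoformate, COC(OC)OC
Why: Mukaiyama-type addition of the silyl enol ether to the dimethoxycarbenium ion released from the orthoformate forms the C3–CH(OMe)2 bond only at the carbon fixed in step 1, the isolated trisubstituted alkene being far less nucleophilic at –78 °C; the C3 stereocentre is racemic and is removed in step 3.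

**Step 3**
Reactants: 4 3-(dimethoxymethyl)-6-methylhept-5-en-2-one
Product: 5 (E)-3-(methoxymethylidene)-6-methylhept-5-en-2-one
Conditions: PPTS (5 mol%), PhMe, 100 °C, MeOH distilled off
Reagents that add atoms: none
Why: Acid-catalysed β-elimination of methanol from the β-keto acetal gives the vinylogous ester, and reversible methanol addition under these conditions should let the double bond settle in the more stable E geometry, with the methoxy group anti to the acetyl group.

**Step 4**
Reactants: 5 (E)-3-(methoxymethylidene)-6-methylhept-5-en-2-one
Product: 6 (E)-1-methoxy-2-(3-methylbut-2-enyl)-3-(trimethylsilyloxy)buta-1,3-diene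
Conditions: TMSOTf, Et3N, Et2O, 0 °C; decanted from the ammonium salt, concentrated, used at once
Reagents that add atoms: trimethylsilyl trifluoromethanesulfonate, C[Si](C)(C)OS(=O)(=O)C(F)(F)F
Why: Soft enolisation (O-silylation, then deprotonation of the acetyl methyl group, the only enolisable position) is the standard silyl enol ether formation used for 1-alkoxy-3-silyloxy dienes and leaves the enol ether geometry untouched.

**Step 5**
Reactants: 7 3,3-diethoxyprop-1-yne
Product: 8 propynal
Conditions: 2 M aq. H2SO4, 25 → 45 °C, product distilled out under reduced pressure into a –78 °C trap; dried (MgSO4), diluted with PhMe, used at once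
Reagents that add atoms: water, O
Why: Acid-catalysed acetal hydrolysis through the oxocarbenium ion and the hemiacetal releases the ynal, which is removed from the acid as it forms because it hydrates and polymerises on standing.

**Step 6**
Reactants: 6 (E)-1-methoxy-2-(3-methylbut-2-enyl)-3-(trimethylsilyloxy)buta-1,3-diene; 8 propynal
Product: 11 4-hydroxy-3-(3-methylbut-2-enyl)benzaldehyde, via cyclohexa-1,4-diene cycloadduct 9 (not isolated), via aryl trimethylsilyl ether 10 (not isolated)
Conditions: PhMe, 0 → 25 °C, slight excess of 6, no Lewis acid; then 1 M HCl, THF, 25 °C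
Reagents that add atoms: none
Why: The electron-rich diene and the electron-poor ynal combine in a thermal, concerted but asynchronous normal-demand Diels–Alder reaction, in which the CH2 terminus of 6 (made nucleophilic by both the silyloxy and the methoxy group) bonds to the β-carbon of 8 and the methoxy-bearing terminus to the α-carbon. The six-membered carbocycle is closed by this intermolecular [4+2] cycloaddition, which forms the later aromatic bonds C5–C6 and C1–C2 together and gives cyclohexa-1,4-diene 9. Loss of methanol from 9 (the allylic methoxy group ionises with help from the silyl enol ether, and the ring CH2 then gives up a proton) aromatises the ring to silyl ether 10, and the dilute acid cleaves its O–Si bond to the phenol. The closest known reaction type is the cycloaddition of 1-alkoxy-3-silyloxybuta-1,3-dienes with acetylenic aldehydes, ketones and esters, which gives para-acyl phenols after loss of the alcohol. No stereocentre has to be controlled, since the single sp3 centre of 9 forms as a racemate and is lost on aromatisation. The step needs regioselectivity (formyl para and prenyl ortho to oxygen), secured by the matched donor pattern of the diene and the polarisation of the ynal, and chemoselectivity for C≡C over C=O, secured by the absence of any Lewis acid, while the E-methoxy terminus and the 2-substituent keep the reactive s-cis conformer accessible.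

**Step 7**
Reactants: 11 4-hydroxy-3-(3-methylbut-2-enyl)benzaldehyde; 12 methyl (triphenylphosphoranylidene)acetate
Product: 13 methyl (E)-3-[4-hydroxy-3-(3-methylbut-2-enyl)phenyl]prop-2-enoate
Conditions: PhMe, 90 °C
Reagents that add atoms: none
Why: Wittig olefination with an ester-stabilised ylide should give the E-alkene, and the free phenol is tolerated because the ylide, although partly protonated by it, still adds to the aldehyde on heating.

**Step 8**
Reactants: 14 (S)-3-hydroxybutanoic acid
Product: 15 (S)-3-acetoxybutanoic acid
Conditions: AcCl (neat, excess), 0 → 25 °C; evaporated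
Reagents that add atoms: acetyl chloride, CC(=O)Cl
Why: O-Acylation of the secondary alcohol by the acid chloride breaks no bond at the stereocentre, so the S configuration is retained.

**Step 9**
Reactants: 15 (S)-3-acetoxybutanoic acid
Product: 16 (S)-3-acetoxybutanoyl chloride
Conditions: (COCl)2, DMF (cat.), CH2Cl2, 0 → 25 °C; evaporated, used crude
Reagents that add atoms: oxalyl chloride, O=C(Cl)C(=O)Cl
Why: Acid chloride formation through the chloroiminium species from DMF and oxalyl chloride runs cold and without base, so the β-acetoxy group is not eliminated and the β-stereocentre is untouched.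

**Step 10**
Reactants: 13 methyl (E)-3-[4-hydroxy-3-(3-methylbut-2-enyl)phenyl]prop-2-enoate; 16 (S)-3-acetoxybutanoyl chloride
Product: 17 methyl (E)-3-[4-[(3S)-3-acetoxybutanoyl]oxy-3-(3-methylbut-2-enyl)phenyl]prop-2-enoate
Conditions: pyridine, CH2Cl2, –10 → 0 °C
Reagents that add atoms: none
Why: Nucleophilic acyl substitution of the acid chloride by the phenol with pyridine as a weak base forms the aryl ester without involving the stereocentre, and pyridine is expected to be too weak a base to eliminate acetate.

**Compound list**
1 | but-3-en-2-one | C=CC(C)=O | starting material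
2 | 2-methylprop-1-enylmagnesium bromide | CC(C)=C[Mg]Br | starting material
3 | (Z)-6-methyl-2-(trimethylsilyloxy)hepta-2,5-diene (E isomer carried along) | C/C(O[Si](C)(C)C)=C/CC=C(C)C | intermediate
4 | 3-(dimethoxymethyl)-6-methylhept-5-en-2-one (racemic) | COC(OC)C(CC=C(C)C)C(C)=O | intermediate
5 | (E)-3-(methoxymethylidene)-6-methylhept-5-en-2-one | CO/C=C(\CC=C(C)C)C(C)=O | intermediate
6 | (E)-1-methoxy-2-(3-methylbut-2-enyl)-3-(trimethylsilyloxy)buta-1,3-diene | CO/C=C(\CC=C(C)C)C(=C)O[Si](C)(C)C | intermediate
7 | 3,3-diethoxyprop-1-yne | C#CC(OCC)OCC | starting material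
8 | propynal | C#CC=O | intermediate
9 | 6-methoxy-5-(3-methylbut-2-enyl)-4-(trimethylsilyloxy)cyclohexa-1,4-diene-1-carbaldehyde (racemic, not isolated) | COC1C(CC=C(C)C)=C(O[Si](C)(C)C)CC=C1C=O | intermediate
10 | 3-(3-methylbut-2-enyl)-4-(trimethylsilyloxy)benzaldehyde (not isolated) | O=Cc1ccc(O[Si](C)(C)C)c(CC=C(C)C)c1 | intermediate
11 | 4-hydroxy-3-(3-methylbut-2-enyl)benzaldehyde | O=Cc1ccc(O)c(CC=C(C)C)c1 | intermediate
12 | methyl (triphenylphosphoranylidene)acetate | COC(=O)C=P(c1ccccc1)(c1ccccc1)c1ccccc1 | starting material
13 | methyl (E)-3-[4-hydroxy-3-(3-methylbut-2-enyl)phenyl]prop-2-enoate | COC(=O)/C=C/c1ccc(O)c(CC=C(C)C)c1 | intermediate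
14 | (S)-3-hydroxybutanoic acid | C[C@H](O)CC(=O)O | starting material
15 | (S)-3-acetoxybutanoic acid | C[C@H](OC(C)=O)CC(=O)O | intermediate
16 | (S)-3-acetoxybutanoyl chloride | C[C@H](OC(C)=O)CC(=O)Cl | intermediate
17 | methyl (E)-3-[4-[(3S)-3-acetoxybutanoyl]oxy-3-(3-methylbut-2-enyl)phenyl]prop-2-enoate | COC(=O)/C=C/c1ccc(OC(=O)C[C@H](C)OC(C)=O)c(CC=C(C)C)c1 | target

**Step count**
Total: 10 steps. Longest linear sequence: 7 steps (steps 1, 2, 3, 4, 6, 7, 10).

**Steps most likely to fail**

Step 6. Propynal may polymerise, or add through its carbonyl group in a hetero-Diels–Alder reaction, faster than the alkyne cycloaddition proceeds. Traces of acid, water or ethanol carried over from step 5 may also desilylate diene 6 back to enone 5. The fallback sets out from 6 and comes back at 11. Diene 6 is heated with methyl propiolate in toluene at 90–110 °C. The cycloadduct, methyl 6-methoxy-5-(3-methylbut-2-enyl)-4-(trimethylsilyloxy)cyclohexa-1,4-diene-1-carboxylate F1, should lose methanol to methyl 3-(3-methylbut-2-enyl)-4-(trimethylsilyloxy)benzoate F2, and dilute HCl work-up should give methyl 4-hydroxy-3-(3-methylbut-2-enyl)benzoate F3. Reduction with LiAlH4 in THF gives 4-(hydroxymethyl)-2-(3-methylbut-2-enyl)phenol F4, and MnO2 in CH2Cl2 oxidises the benzylic alcohol to aldehyde 11.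

Step 2. The silyl enol ether may be protodesilylated by adventitious acid before it adds, or acetal 4 may ionise again under the silyl triflate, lose methanol early and oligomerise as the enone. The fallback sets out from 3 and comes back at 5, passing 4 by. Methyllithium in THF at 0 °C cleaves the O–Si bond of 3 to the regiodefined enolate, lithium 6-methylhepta-2,5-dien-2-olate F5. Formylation at –78 °C with 2,2,2-trifluoroethyl formate and dilute HCl work-up gives 3-(hydroxymethylidene)-6-methylhept-5-en-2-one F6 (the enol form of 2-acetyl-5-methylhex-4-enal). O-Methylation with dimethyl sulfate and K2CO3 in acetone then gives 5.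

Step 10. Base-induced β-elimination of acetate from the activated acyl group, or ketene formation, may divert the acid chloride to a crotonate ester. The fallback sets out from 14 and 13 and comes back at 17; the acetate is put on last, when the acyl group is no longer activated.
- Acid 14 is bis-silylated with tert-butyldimethylsilyl chloride and imidazole in DMF to tert-butyldimethylsilyl (S)-3-(tert-butyldimethylsilyloxy)butanoate F7.
- The silyl ester is cleaved with aqueous methanol containing a catalytic amount of K2CO3 to (S)-3-(tert-butyldimethylsilyloxy)butanoic acid F8.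
- Steglich esterification of 13 with F8 (EDC·HCl, catalytic DMAP, CH2Cl2) gives methyl (E)-3-[4-[(3S)-3-(tert-butyldimethylsilyloxy)butanoyl]oxy-3-(3-methylbut-2-enyl)phenyl]prop-2-enoate F9.
- HF·pyridine in THF at 0 °C frees methyl (E)-3-[4-[(3S)-3-hydroxybutanoyl]oxy-3-(3-methylbut-2-enyl)phenyl]prop-2-enoate F10.
- Acetic anhydride and pyridine in CH2Cl2 acetylate F10 to 17.

**Further compounds**
F1 | step 6 | methyl 6-methoxy-5-(3-methylbut-2-enyl)-4-(trimethylsilyloxy)cyclohexa-1,4-diene-1-carboxylate (racemic) | COC(=O)C1=CCC(O[Si](C)(C)C)=C(CC=C(C)C)C1OC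
F2 | step 6 | methyl 3-(3-methylbut-2-enyl)-4-(trimethylsilyloxy)benzoate | COC(=O)c1ccc(O[Si](C)(C)C)c(CC=C(C)C)c1
F3 | step 6 | methyl 4-hydroxy-3-(3-methylbut-2-enyl)benzoate | COC(=O)c1ccc(O)c(CC=C(C)C)c1
F4 | step 6 | 4-(hydroxymethyl)-2-(3-methylbut-2-enyl)phenol | OCc1ccc(O)c(CC=C(C)C)c1
F5 | step 2 | lithium 6-methylhepta-2,5-dien-2-olate | [Li]OC(C)=CCC=C(C)C
F6 | step 2 | 3-(hydroxymethylidene)-6-methylhept-5-en-2-one | CC(=O)C(CC=C(C)C)=CO
F7 | step 10 | tert-butyldimethylsilyl (S)-3-(tert-butyldimethylsilyloxy)butanoate | C[C@H](O[Si](C)(C)C(C)(C)C)CC(=O)O[Si](C)(C)C(C)(C)C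
F8 | step 10 | (S)-3-(tert-butyldimethylsilyloxy)butanoic acid | C[C@H](O[Si](C)(C)C(C)(C)C)CC(=O)O
F9 | step 10 | methyl (E)-3-[4-[(3S)-3-(tert-butyldimethylsilyloxy)butanoyl]oxy-3-(3-methylbut-2-enyl)phenyl]prop-2-enoate | COC(=O)/C=C/c1ccc(OC(=O)C[C@H](C)O[Si](C)(C)C(C)(C)C)c(CC=C(C)C)c1
F10 | step 10 | methyl (E)-3-[4-[(3S)-3-hydroxybutanoyl]oxy-3-(3-methylbut-2-enyl)phenyl]prop-2-enoate | COC(=O)/C=C/c1ccc(OC(=O)C[C@H](C)O)c(CC=C(C)C)c1
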